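**Retrosynthetic overview**

1. The furanone ring (O–C3=C2–C1(=O)–C10) is a cyclodehydrated 1,3-diketone (C1, C3) carrying the C10 hydroxyl, and a C1–C2–C3 1,3-dioxygenated unit is the retron of a 2-isoxazoline. C2–C3 (with O–C1) is therefore made by an intramolecular nitrile oxide–alkene (3+2) cycloaddition that also closes the ten-membered carbocycle; the cis C4=C5 olefin and the cis-fused C6/C7 lactone turn both chain ends to the same side.
2. The acyclic 2,3-seco precursor comes from a C6–C7 indium Barbier allylation/lactonisation of a (Z)-2-(bromomethyl)enoate with a lactol.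
3. The bromide comes from (R)-linalool, which supplies the C10 stereocentre, C14, C9, C8, C7 and the C1=C2 vinyl dipolarophile. C8–O is set by organocatalytic α-oxyamination, and C11–C13 come from methyl propiolate.
4. The lactol comes from 4-(hydroxymethyl)butenolide, a temporary ring that fixes the C4=C5 geometry and tells C3–O from C15–O.
5. Ring order: γ-lactone (step 8), then isoxazoline plus ten-membered carbocycle (step 11), then furanone (step 15).

Key step: step 11

Remark: atoms are numbered C1–C15 as in the germacrane skeleton of the target (C1 ketone, C3 enol-ether carbon, C4=C5, C6–O lactone, C8 ester, C10 with methyl C14, C11=C13, C12 lactone carbonyl, C15 hydroxymethyl); acyclic intermediates are named as 2,3-secogermacranes.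
Remark: the target is taken exactly as drawn, i.e. 6S,7R,8R,10R with a cis-fused C6/C7 lactone; CIP descriptors of intermediates change where substituent priorities change.
Remark: the sense of induction of the imidazolidinone in step 3 is assigned by analogy with other enamine α-functionalisations; the catalyst enantiomer that gives the 2R aldehyde is meant.
Remark: C1 (steps 11–13) and C11 (steps 9–12) are transient stereocentres of no consequence and are left undefined.

**Route**

Step 1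
Reactants: 1 (R)-linalool
Product: 2 (3R)-3,7-dimethyl-3-(triethylsilyloxy)octa-1,6-diene
Conditions: TESOTf, 2,6-lutidine, CH2Cl2, −78 → 0 °C
Reagents that add atoms: triethylsilyl trifluoromethanesulfonate, CC[Si](CC)(CC)OS(=O)(=O)C(F)(F)F
Why: O-silylation of the tertiary allylic alcohol with a silyl triflate; it prevents lactol formation after the cleavage in step 2 and leaves the chiral-pool C10 centre untouched.

Step 2
Reactants: 2 (3R)-3,7-dimethyl-3-(triethylsilyloxy)octa-1,6-diene
Product: 4 (4R)-4-methyl-4-(triethylsilyloxy)hex-5-enal, via ozonide 3 (not isolated)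
Conditions: O3 (one equivalent, indicator end-point), CH2Cl2, −78 °C; then Me2S, −78 °C → rt
Reagents that add atoms: ozone, O=[O+][O-]
Why: chemoselective ozonolysis; electrophilic ozone should attack the electron-rich trisubstituted olefin much faster than the vinyl group next to the quaternary silyloxy carbon.

Step 3
Reactants: 4 (4R)-4-methyl-4-(triethylsilyloxy)hex-5-enal
Product: 5 (2R,4R)-4-methyl-2-[(2,2,6,6-tetramethylpiperidin-1-yl)oxy]-4-(triethylsilyloxy)hex-5-enal
Conditions: TEMPO, CuCl2·2H2O (10 mol%), (5R)-5-benzyl-2,2,3-trimethylimidazolidin-4-one·TFA (20 mol%), acetone, air, −20 °C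
Reagents that add atoms: TEMPO, CC1(C)CCCC(C)(C)N1[O]
Why: enamine-mediated organocatalytic α-oxyamination of an aldehyde; the catalyst shields one enamine face and so sets C8 under catalyst control, and the bulky alkoxyamine then serves as a non-chelating protecting group for C8–O.

Step 4
Reactants: 5 (2R,4R)-4-methyl-2-[(2,2,6,6-tetramethylpiperidin-1-yl)oxy]-4-(triethylsilyloxy)hex-5-enal; 6 methyl propiolate
Product: 8 methyl 2-[(1RS,2R,4R)-1-hydroxy-4-methyl-2-[(2,2,6,6-tetramethylpiperidin-1-yl)oxy]-4-(triethylsilyloxy)hex-5-en-1-yl]prop-2-enoate, via vinylalane 7 (not isolated)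
Conditions: 6, diisobutylaluminium hydride, NMO, THF, 0 °C; then 5, 0 °C → rt; Rochelle salt work-up
Reagents that add atoms: none
Why: vinylalumination (hydroalumination of the propiolate, then 1,2-addition to the aldehyde) gives the Morita–Baylis–Hillman-type adduct quickly and without prolonged amine base that could epimerise C8; the C7 carbinol configuration is erased in step 5.

Step 5
Reactants: 8 methyl 2-[(1RS,2R,4R)-1-hydroxy-4-methyl-2-[(2,2,6,6-tetramethylpiperidin-1-yl)oxy]-4-(triethylsilyloxy)hex-5-en-1-yl]prop-2-enoate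
Product: 9 methyl (2Z,4R,6R)-2-(bromomethyl)-6-methyl-4-[(2,2,6,6-tetramethylpiperidin-1-yl)oxy]-6-(triethylsilyloxy)octa-2,7-dienoate
Conditions: NBS, Me2S, CH2Cl2, 0 °C → rt
Reagents that add atoms: N-bromosuccinimide, O=C1CCC(=O)N1Br
Why: bromination with allylic transposition (SN2′ attack of bromide on the alkoxysulfonium salt); the thermodynamically preferred (Z)-2-(bromomethyl)enoate, with C8 cis to CH2Br, is expected.

Step 6
Reactants: 10 4-(hydroxymethyl)furan-2(5H)-one
Product: 11 4-[(tert-butyldiphenylsilyloxy)methyl]furan-2(5H)-one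
Conditions: TBDPSCl, imidazole, DMF, 0 °C → rt
Reagents that add atoms: tert-butyl(chloro)diphenylsilane, CC(C)(C)[Si](Cl)(c1ccccc1)c1ccccc1
Why: silylation of the primary alcohol (future C15–OH); the butenolide ring keeps the future C3 oxygen cis to the future C6 carbon and so distinguishes it from C15.

Step 7
Reactants: 11 4-[(tert-butyldiphenylsilyloxy)methyl]furan-2(5H)-one
Product: 12 4-[(tert-butyldiphenylsilyloxy)methyl]-2,5-dihydrofuran-2-ol
Conditions: diisobutylaluminium hydride (1.1 equiv), CH2Cl2, −78 °C; Rochelle salt, neutral work-up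
Reagents that add atoms: none
Why: partial reduction of the lactone to the lactol through the tetrahedral aluminate, giving a masked (Z)-4-hydroxy-enal whose ring preserves the olefin geometry.

Step 8
Reactants: 9 methyl (2Z,4R,6R)-2-(bromomethyl)-6-methyl-4-[(2,2,6,6-tetramethylpiperidin-1-yl)oxy]-6-(triethylsilyloxy)octa-2,7-dienoate; 12 4-[(tert-butyldiphenylsilyloxy)methyl]-2,5-dihydrofuran-2-ol
Product: 14 (4E,6S,7S,8R,10R)-15-(tert-butyldiphenylsilyloxy)-3-hydroxy-8-[(2,2,6,6-tetramethylpiperidin-1-yl)oxy]-10-(triethylsilyloxy)-2,3-secogermacra-1,4,11(13)-trien-12,6-olide, via hydroxy ester 13 (not isolated)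
Conditions: indium powder, THF/H2O (1:1), rt; then TsOH·H2O (5 mol%), CH2Cl2, 0 °C
Reagents that add atoms: none
Why: Barbier allylation of the open form of the lactol through a closed chair transition state, in which the (Z)-bromide places C8 axial and should give the syn adduct (cis-lactone after acid-catalysed lactonisation), while allylic strain at C8 (H eclipsing the CH2In arm, the C9 chain anti to the incoming aldehyde, the non-chelating oxygen outside) should set C6 and C7 relative to C8.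

Step 9
Reactants: 14 (4E,6S,7S,8R,10R)-15-(tert-butyldiphenylsilyloxy)-3-hydroxy-8-[(2,2,6,6-tetramethylpiperidin-1-yl)oxy]-10-(triethylsilyloxy)-2,3-secogermacra-1,4,11(13)-trien-12,6-olide
Product: 16 (4E,6S,7R,8R,10R)-15-(tert-butyldiphenylsilyloxy)-3,8,10-trihydroxy-13-(4-methylbenzenesulfonyl)-2,3-secogermacra-1,4-dien-12,6-olide, via sulfone 15 (not isolated)
Conditions: sodium p-toluenesulfinate, AcOH/THF/H2O (3:1:1), rt; then Zn dust, 50 °C
Reagents that add atoms: sodium p-toluenesulfinate, Cc1ccc(cc1)S(=O)[O-].[Na+]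
Why: sulfa-Michael addition masks the α-methylene lactone, which would otherwise capture the nitrile oxide in a six-membered cycloaddition; Zn/AcOH reduction then cleaves the alkoxyamine N–O bond and the warm aqueous acid hydrolyses the tertiary silyl ether.

Step 10
Reactants: 16 (4E,6S,7R,8R,10R)-15-(tert-butyldiphenylsilyloxy)-3,8,10-trihydroxy-13-(4-methylbenzenesulfonyl)-2,3-secogermacra-1,4-dien-12,6-olide
Product: 18 (4E,6S,7R,8R,10R)-15-(tert-butyldiphenylsilyloxy)-8,10-dihydroxy-3-(hydroxyimino)-13-(4-methylbenzenesulfonyl)-2,3-secogermacra-1,4-dien-12,6-olide, via enal 17 (not isolated)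
Conditions: MnO2, CH2Cl2, rt; filter; then NH2OH·HCl, NaOAc, MeOH, 0 °C
Reagents that add atoms: hydroxylamine hydrochloride, NO.Cl
Why: allylic oxidation (only the primary allylic C3–OH is activated towards MnO2) followed at once by oxime condensation, so that the configurationally labile (Z)-enal is not stored.

Step 11
Reactants: 18 (4E,6S,7R,8R,10R)-15-(tert-butyldiphenylsilyloxy)-8,10-dihydroxy-3-(hydroxyimino)-13-(4-methylbenzenesulfonyl)-2,3-secogermacra-1,4-dien-12,6-olide
Product: 21 (4E,6S,7R,8R,10R)-15-(tert-butyldiphenylsilyloxy)-8,10-dihydroxy-13-(4-methylbenzenesulfonyl)-1,3-(epoxynitrilo)germacr-4-en-12,6-olide, via hydroximoyl chloride 19 (not isolated), via nitrile oxide 20 (not isolated)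
Conditions: NCS, DMF, 0 °C → rt; then syringe-pump addition to KHCO3, EtOAc, 45 °C (final 0.001 M)
Reagents that add atoms: none
Why: Chlorination of the aldoxime and slow dehydrochlorination generate the α,β-unsaturated nitrile oxide 20 at high dilution, which adds across the C1=C2 vinyl group in a concerted (3+2) cycloaddition that forms C2–C3 and O–C1 together. The closest known reaction type is the intramolecular nitrile oxide–alkene cycloaddition used to make macrocyclic, bridged (3,5-disubstituted) isoxazolines. The isoxazoline ring is closed by the cycloaddition itself, and the ten-membered carbocycle is closed in the bridging mode, by bonding C3 to the terminal alkene carbon C2 (formally a 10-endo closure). The only new stereocentre, C1, is set by the transannular approach of the tethered dipole and is inconsequential because it becomes the C1 ketone in step 14. The step needs regioselectivity (C3 to C2, not C1), chemoselectivity and ring closure ahead of dimerisation: the first follows from the preference of nitrile oxides for the unsubstituted alkene terminus, reinforced by the quaternary C10 next to C1, and the second from the sulfone mask on C11=C13. The third rests on high dilution, on the cis C4=C5 olefin, the cis-fused lactone and the gem-disubstituted C10 holding C3 and the vinyl group on the same side, and on hydrogen bonding of the free C10–OH to the nitrile oxide oxygen.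

Step 12
Reactants: 21 (4E,6S,7R,8R,10R)-15-(tert-butyldiphenylsilyloxy)-8,10-dihydroxy-13-(4-methylbenzenesulfonyl)-1,3-(epoxynitrilo)germacr-4-en-12,6-olide
Product: 23 (4E,6S,7R,8R,10R)-15-(tert-butyldiphenylsilyloxy)-10-hydroxy-8-(3-methylbutanoyloxy)-1,3-(epoxynitrilo)germacra-4,11(13)-dien-12,6-olide, via sulfone ester 22 (not isolated)
Conditions: isovaleryl chloride, pyridine, DMAP (cat.), CH2Cl2, 0 °C; then DBU, 0 °C → rt
Reagents that add atoms: 3-methylbutanoyl chloride, CC(C)CC(Cl)=O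
Why: acylation of the only reactive (secondary C8) hydroxyl, the tertiary C10–OH being inert, then E1cB elimination of sulfinate to restore the α-methylene lactone; the strong base is used only after the C8–OH that could translactonise has been capped.

Step 13
Reactants: 23 (4E,6S,7R,8R,10R)-15-(tert-butyldiphenylsilyloxy)-10-hydroxy-8-(3-methylbutanoyloxy)-1,3-(epoxynitrilo)germacra-4,11(13)-dien-12,6-olide
Product: 25 (4Z,6S,7R,8R,10R)-15-(tert-butyldiphenylsilyloxy)-1,10-dihydroxy-8-(3-methylbutanoyloxy)-3-oxogermacra-4,11(13)-dien-12,6-olide, via hydroxy imine 24 (not isolated)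
Conditions: Mo(CO)6, MeCN/H2O (10:1), 80 °C
Reagents that add atoms: water, O
Why: reductive N–O cleavage of the 2-isoxazoline by zerovalent molybdenum and hydrolysis of the β-hydroxy imine; olefins, esters and the silyl ether are inert, and the free C10–OH can hold the product as its transannular hemiketal, which should protect it from retro-aldol cleavage.

Step 14
Reactants: 25 (4Z,6S,7R,8R,10R)-15-(tert-butyldiphenylsilyloxy)-1,10-dihydroxy-8-(3-methylbutanoyloxy)-3-oxogermacra-4,11(13)-dien-12,6-olide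
Product: 26 (4Z,6S,7R,8R,10R)-15-(tert-butyldiphenylsilyloxy)-10-hydroxy-8-(3-methylbutanoyloxy)-1,3-dioxogermacra-4,11(13)-dien-12,6-olide
Conditions: Dess–Martin periodinane (1.2 equiv), CH2Cl2, 0 °C → rt
Reagents that add atoms: none
Why: hypervalent-iodine oxidation of the secondary C1 alcohol to the ketone; the tertiary C10 hydroxyl (or its hemiketal) cannot be oxidised.

Step 15
Reactants: 26 (4Z,6S,7R,8R,10R)-15-(tert-butyldiphenylsilyloxy)-10-hydroxy-8-(3-methylbutanoyloxy)-1,3-dioxogermacra-4,11(13)-dien-12,6-olide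
Product: 28 (4Z,6S,7R,8R,10R)-15-hydroxy-8-(3-methylbutanoyloxy)-1-oxo-3,10-epoxygermacra-2,4,11(13)-trien-12,6-olide, via silyl ether 27 (not isolated)
Conditions: HF·pyridine, THF/pyridine, 0 °C → rt
Reagents that add atoms: none
Why: acid-mediated 5-exo addition of the C10 hydroxyl to the C3 ketone and dehydration of the hemiketal (the α′-hydroxy-1,3-diketone to 3(2H)-furanone closure), then fluoride cleavage of the primary silyl ether; no stereocentre is touched.

**Compound list**

1 | (R)-linalool, (3R)-3,7-dimethylocta-1,6-dien-3-ol | C=C[C@](C)(O)CCC=C(C)C | starting material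
2 | (3R)-3,7-dimethyl-3-(triethylsilyloxy)octa-1,6-diene | C=C[C@](C)(O[Si](CC)(CC)CC)CCC=C(C)C | intermediate
3 | 3,3-dimethyl-5-[(3R)-3-methyl-3-(triethylsilyloxy)pent-4-en-1-yl]-1,2,4-trioxolane (ozonide) | C=C[C@](C)(O[Si](CC)(CC)CC)CCC1OOC(C)(C)O1 | intermediate (not isolated)
4 | (4R)-4-methyl-4-(triethylsilyloxy)hex-5-enal | C=C[C@](C)(O[Si](CC)(CC)CC)CCC=O | intermediate
5 | (2R,4R)-4-methyl-2-[(2,2,6,6-tetramethylpiperidin-1-yl)oxy]-4-(triethylsilyloxy)hex-5-enal | C=C[C@](C)(O[Si](CC)(CC)CC)C[C@@H](ON1C(C)(C)CCCC1(C)C)C=O | intermediate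
6 | methyl propiolate | C#CC(=O)OC | starting material
7 | methyl 2-(diisobutylalumanyl)prop-2-enoate (vinylalane) | C=C([Al](CC(C)C)CC(C)C)C(=O)OC | intermediate (not isolated)
8 | methyl 2-[(1RS,2R,4R)-1-hydroxy-4-methyl-2-[(2,2,6,6-tetramethylpiperidin-1-yl)oxy]-4-(triethylsilyloxy)hex-5-en-1-yl]prop-2-enoate | C=C[C@](C)(O[Si](CC)(CC)CC)C[C@@H](ON1C(C)(C)CCCC1(C)C)C(O)C(=C)C(=O)OC | intermediate
9 | methyl (2Z,4R,6R)-2-(bromomethyl)-6-methyl-4-[(2,2,6,6-tetramethylpiperidin-1-yl)oxy]-6-(triethylsilyloxy)octa-2,7-dienoate | C=C[C@](C)(O[Si](CC)(CC)CC)C[C@@H](ON1C(C)(C)CCCC1(C)C)/C=C(\CBr)C(=O)OC | intermediate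
10 | 4-(hydroxymethyl)furan-2(5H)-one | O=C1C=C(CO)CO1 | starting material
11 | 4-[(tert-butyldiphenylsilyloxy)methyl]furan-2(5H)-one | O=C1C=C(CO[Si](c2ccccc2)(c2ccccc2)C(C)(C)C)CO1 | intermediate
12 | 4-[(tert-butyldiphenylsilyloxy)methyl]-2,5-dihydrofuran-2-ol (racemic lactol) | OC1C=C(CO[Si](c2ccccc2)(c2ccccc2)C(C)(C)C)CO1 | intermediate
13 | methyl (4E,6S,7S,8R,10R)-15-(tert-butyldiphenylsilyloxy)-3,6-dihydroxy-8-[(2,2,6,6-tetramethylpiperidin-1-yl)oxy]-10-(triethylsilyloxy)-2,3-secogermacra-1,4,11(13)-trien-12-oate | C=C(C(=O)OC)[C@@H]([C@@H](O)/C=C(/CO[Si](c1ccccc1)(c1ccccc1)C(C)(C)C)CO)[C@H](ON1C(C)(C)CCCC1(C)C)C[C@@](C)(O[Si](CC)(CC)CC)C=C | intermediate (not isolated)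
14 | (4E,6S,7S,8R,10R)-15-(tert-butyldiphenylsilyloxy)-3-hydroxy-8-[(2,2,6,6-tetramethylpiperidin-1-yl)oxy]-10-(triethylsilyloxy)-2,3-secogermacra-1,4,11(13)-trien-12,6-olide (cis-disubstituted α-methylene-γ-butyrolactone) | C=C1C(=O)O[C@@H](/C=C(/CO[Si](c2ccccc2)(c2ccccc2)C(C)(C)C)CO)[C@H]1[C@H](ON3C(C)(C)CCCC3(C)C)C[C@@](C)(O[Si](CC)(CC)CC)C=C | intermediate
15 | (4E,6S,7S,8R,10R)-15-(tert-butyldiphenylsilyloxy)-3-hydroxy-13-(4-methylbenzenesulfonyl)-8-[(2,2,6,6-tetramethylpiperidin-1-yl)oxy]-10-(triethylsilyloxy)-2,3-secogermacra-1,4-dien-12,6-olide | Cc1ccc(cc1)S(=O)(=O)CC1C(=O)O[C@@H](/C=C(/CO[Si](c2ccccc2)(c2ccccc2)C(C)(C)C)CO)[C@H]1[C@H](ON3C(C)(C)CCCC3(C)C)C[C@@](C)(O[Si](CC)(CC)CC)C=C | intermediate (not isolated)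
16 | (4E,6S,7R,8R,10R)-15-(tert-butyldiphenylsilyloxy)-3,8,10-trihydroxy-13-(4-methylbenzenesulfonyl)-2,3-secogermacra-1,4-dien-12,6-olide | Cc1ccc(cc1)S(=O)(=O)CC1C(=O)O[C@@H](/C=C(/CO[Si](c2ccccc2)(c2ccccc2)C(C)(C)C)CO)[C@H]1[C@H](O)C[C@@](C)(O)C=C | intermediate
17 | (4Z,6S,7R,8R,10R)-15-(tert-butyldiphenylsilyloxy)-8,10-dihydroxy-13-(4-methylbenzenesulfonyl)-3-oxo-2,3-secogermacra-1,4-dien-12,6-olide (Z-enal) | Cc1ccc(cc1)S(=O)(=O)CC1C(=O)O[C@@H](/C=C(/CO[Si](c2ccccc2)(c2ccccc2)C(C)(C)C)C=O)[C@H]1[C@H](O)C[C@@](C)(O)C=C | intermediate (not isolated)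
18 | (4E,6S,7R,8R,10R)-15-(tert-butyldiphenylsilyloxy)-8,10-dihydroxy-3-(hydroxyimino)-13-(4-methylbenzenesulfonyl)-2,3-secogermacra-1,4-dien-12,6-olide | Cc1ccc(cc1)S(=O)(=O)CC1C(=O)O[C@@H](/C=C(/CO[Si](c2ccccc2)(c2ccccc2)C(C)(C)C)C=NO)[C@H]1[C@H](O)C[C@@](C)(O)C=C | intermediate
19 | (4Z,6S,7R,8R,10R)-15-(tert-butyldiphenylsilyloxy)-3-chloro-8,10-dihydroxy-3-(hydroxyimino)-13-(4-methylbenzenesulfonyl)-2,3-secogermacra-1,4-dien-12,6-olide | Cc1ccc(cc1)S(=O)(=O)CC1C(=O)O[C@@H](/C=C(/CO[Si](c2ccccc2)(c2ccccc2)C(C)(C)C)C(Cl)=NO)[C@H]1[C@H](O)C[C@@](C)(O)C=C | intermediate (not isolated)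
20 | nitrile oxide at C3 (C3≡N–O) of (4E,6S,7R,8R,10R)-15-(tert-butyldiphenylsilyloxy)-8,10-dihydroxy-13-(4-methylbenzenesulfonyl)-2,3-secogermacra-1,4-dien-12,6-olide | Cc1ccc(cc1)S(=O)(=O)CC1C(=O)O[C@@H](/C=C(/CO[Si](c2ccccc2)(c2ccccc2)C(C)(C)C)C#[N+][O-])[C@H]1[C@H](O)C[C@@](C)(O)C=C | intermediate (not isolated)
21 | (4E,6S,7R,8R,10R)-15-(tert-butyldiphenylsilyloxy)-8,10-dihydroxy-13-(4-methylbenzenesulfonyl)-1,3-(epoxynitrilo)germacr-4-en-12,6-olide (2-isoxazoline with O on C1 and C=N at C3) | Cc5ccc(cc5)S(=O)(=O)CC1C(=O)O[C@H]2/C=C(/CO[Si](c4ccccc4)(c4ccccc4)C(C)(C)C)C3=NOC(C3)[C@](C)(O)C[C@@H](O)[C@@H]12 | intermediate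
22 | (4E,6S,7R,8R,10R)-15-(tert-butyldiphenylsilyloxy)-10-hydroxy-8-(3-methylbutanoyloxy)-13-(4-methylbenzenesulfonyl)-1,3-(epoxynitrilo)germacr-4-en-12,6-olide | Cc5ccc(cc5)S(=O)(=O)CC1C(=O)O[C@H]2/C=C(/CO[Si](c4ccccc4)(c4ccccc4)C(C)(C)C)C3=NOC(C3)[C@](C)(O)C[C@@H](OC(=O)CC(C)C)[C@@H]12 | intermediate (not isolated)
23 | (4E,6S,7R,8R,10R)-15-(tert-butyldiphenylsilyloxy)-10-hydroxy-8-(3-methylbutanoyloxy)-1,3-(epoxynitrilo)germacra-4,11(13)-dien-12,6-olide | C=C1C(=O)O[C@H]2/C=C(/CO[Si](c4ccccc4)(c4ccccc4)C(C)(C)C)C3=NOC(C3)[C@](C)(O)C[C@@H](OC(=O)CC(C)C)[C@@H]12 | intermediate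
24 | (4E,6S,7R,8R,10R)-15-(tert-butyldiphenylsilyloxy)-1,10-dihydroxy-3-imino-8-(3-methylbutanoyloxy)germacra-4,11(13)-dien-12,6-olide | C=C1C(=O)O[C@H]2/C=C(/CO[Si](c3ccccc3)(c3ccccc3)C(C)(C)C)C(=N)CC(O)[C@](C)(O)C[C@@H](OC(=O)CC(C)C)[C@@H]12 | intermediate (not isolated)
25 | (4Z,6S,7R,8R,10R)-15-(tert-butyldiphenylsilyloxy)-1,10-dihydroxy-8-(3-methylbutanoyloxy)-3-oxogermacra-4,11(13)-dien-12,6-olide | C=C1C(=O)O[C@H]2/C=C(/CO[Si](c3ccccc3)(c3ccccc3)C(C)(C)C)C(=O)CC(O)[C@](C)(O)C[C@@H](OC(=O)CC(C)C)[C@@H]12 | intermediate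
26 | (4Z,6S,7R,8R,10R)-15-(tert-butyldiphenylsilyloxy)-10-hydroxy-8-(3-methylbutanoyloxy)-1,3-dioxogermacra-4,11(13)-dien-12,6-olide | C=C1C(=O)O[C@H]2/C=C(/CO[Si](c3ccccc3)(c3ccccc3)C(C)(C)C)C(=O)CC(=O)[C@](C)(O)C[C@@H](OC(=O)CC(C)C)[C@@H]12 | intermediate
27 | (4Z,6S,7R,8R,10R)-15-(tert-butyldiphenylsilyloxy)-8-(3-methylbutanoyloxy)-1-oxo-3,10-epoxygermacra-2,4,11(13)-trien-12,6-olide | C=C1C(=O)O[C@H]2/C=C(/CO[Si](c4ccccc4)(c4ccccc4)C(C)(C)C)C3=CC(=O)[C@@](C)(C[C@@H](OC(=O)CC(C)C)[C@@H]12)O3 | intermediate (not isolated)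
28 | (4Z,6S,7R,8R,10R)-15-hydroxy-8-(3-methylbutanoyloxy)-1-oxo-3,10-epoxygermacra-2,4,11(13)-trien-12,6-olide (CNP0171896.2) | C=C1C(=O)O[C@H]2/C=C(/CO)C3=CC(=O)[C@@](C)(C[C@@H](OC(=O)CC(C)C)[C@@H]12)O3 | target

**Step count and risks**

Total step count: 15. Longest linear sequence: 13 steps (steps 1–5 and 8–15, from (R)-linalool).

Steps most likely to fail:

1. Step 11. The ten-membered ring closure may be too slow at the dilution needed, so that dimerisation of the nitrile oxide to furoxans or intermolecular cycloaddition takes over. The fallback forms the same C2–C3 bond by an anionic ring closure; it sets out from enal 17 (isolated after the MnO2 filtration of step 10) and returns at diketone 26. Acylation of the C8 hydroxyl (isovaleryl chloride, pyridine, DMAP) would give the enal isovalerate F1. NBS in wet THF should convert the vinyl group, the conjugated C4=C5 olefin being deactivated, into the bromohydrin F2, and Dess–Martin oxidation would give the α-bromo ketone F3. SmI2 (THF, −78 °C, high dilution) would then generate the samarium enolate at C2, which adds to the C3 aldehyde in an intramolecular Reformatsky-type aldol reaction, a reaction type used for medium-ring carbocycles, to give the ring-closed β-hydroxy ketone F4. Dess–Martin oxidation to the sulfone-masked diketone F5 and DBU elimination of sulfinate would then lead to 26.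

2. Step 8. The allylindium addition may show poor facial selectivity with respect to the C8 stereocentre: the syn C6/C7 relationship should hold, but the pair may form on the wrong face if the allylic-strain model does not describe the real transition state. The fallback replaces substrate control by catalyst control; it sets out from bromide 9 and returns at hydroxy ester 13. Borylation of 9 (B2pin2, Pd2(dba)3 as zerovalent palladium source, toluene/DMSO) would give the allylboronate F6. Its allylboration of the open form of 12 would be catalysed by a chiral BINOL-derived phosphoric acid (3,3′-bis(2,4,6-triisopropylphenyl)-1,1′-binaphthyl-2,2′-diyl hydrogen phosphate, matched enantiomer, toluene, 4 Å MS). It would pass through the same closed chair transition state, hence the same syn relationship, but with the aldehyde face chosen by the catalyst; hydrolytic work-up gives 13, which is lactonised as in step 8.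

3. Step 14. The hypervalent iodine reagent may over-oxidise, either by glycol-type cleavage of the C1/C10 diol or by hydroxylation at C2 of the enolised β-diketone. The fallback reverses the order of cyclisation and oxidation; it sets out from 25 and returns at silyl ether 27. Mild acid (PPTS, 4 Å MS, CH2Cl2) should dehydrate the transannular hemiketal of 25 to the cyclic enol ether alcohol F7; aromatisation is impossible because C10 is quaternary. Its C1 hydroxyl is now allylic and the C10 oxygen is an ether, so MnO2 can oxidise it selectively to 27, which is then desilylated under the conditions of step 15.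

Further compounds
F1 | step 11 | (4Z,6S,7R,8R,10R)-15-(tert-butyldiphenylsilyloxy)-10-hydroxy-8-(3-methylbutanoyloxy)-13-(4-methylbenzenesulfonyl)-3-oxo-2,3-secogermacra-1,4-dien-12,6-olide | Cc1ccc(cc1)S(=O)(=O)CC1C(=O)O[C@@H](/C=C(/CO[Si](c2ccccc2)(c2ccccc2)C(C)(C)C)C=O)[C@H]1[C@H](OC(=O)CC(C)C)C[C@@](C)(O)C=C
F2 | step 11 | (4Z,6S,7R,8R,10R)-2-bromo-15-(tert-butyldiphenylsilyloxy)-1,10-dihydroxy-8-(3-methylbutanoyloxy)-13-(4-methylbenzenesulfonyl)-3-oxo-2,3-secogermacr-4-en-12,6-olide | Cc1ccc(cc1)S(=O)(=O)CC1C(=O)O[C@@H](/C=C(/CO[Si](c2ccccc2)(c2ccccc2)C(C)(C)C)C=O)[C@H]1[C@H](OC(=O)CC(C)C)C[C@@](C)(O)C(O)CBr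
F3 | step 11 | (4Z,6S,7R,8R,10R)-2-bromo-15-(tert-butyldiphenylsilyloxy)-10-hydroxy-8-(3-methylbutanoyloxy)-13-(4-methylbenzenesulfonyl)-1,3-dioxo-2,3-secogermacr-4-en-12,6-olide | Cc1ccc(cc1)S(=O)(=O)CC1C(=O)O[C@@H](/C=C(/CO[Si](c2ccccc2)(c2ccccc2)C(C)(C)C)C=O)[C@H]1[C@H](OC(=O)CC(C)C)C[C@@](C)(O)C(=O)CBr
F4 | step 11 | (4Z,6S,7R,8R,10R)-15-(tert-butyldiphenylsilyloxy)-3,10-dihydroxy-8-(3-methylbutanoyloxy)-13-(4-methylbenzenesulfonyl)-1-oxogermacr-4-en-12,6-olide | Cc5ccc(cc5)S(=O)(=O)CC1C(=O)O[C@H]2/C=C(/CO[Si](c4ccccc4)(c4ccccc4)C(C)(C)C)C(O)CC(=O)[C@](C)(O)C[C@@H](OC(=O)CC(C)C)[C@@H]12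
F5 | step 11 | (4Z,6S,7R,8R,10R)-15-(tert-butyldiphenylsilyloxy)-10-hydroxy-8-(3-methylbutanoyloxy)-13-(4-methylbenzenesulfonyl)-1,3-dioxogermacr-4-en-12,6-olide | Cc5ccc(cc5)S(=O)(=O)CC1C(=O)O[C@H]2/C=C(/CO[Si](c4ccccc4)(c4ccccc4)C(C)(C)C)C(=O)CC(=O)[C@](C)(O)C[C@@H](OC(=O)CC(C)C)[C@@H]12
F6 | step 8 | methyl (2E,4R,6R)-6-methyl-2-[(4,4,5,5-tetramethyl-1,3,2-dioxaborolan-2-yl)methyl]-4-[(2,2,6,6-tetramethylpiperidin-1-yl)oxy]-6-(triethylsilyloxy)octa-2,7-dienoate | C=C[C@](C)(O[Si](CC)(CC)CC)C[C@@H](ON1C(C)(C)CCCC1(C)C)/C=C(\CB1OC(C)(C)C(C)(C)O1)C(=O)OC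
F7 | step 14 | (4Z,6S,7R,8R,10R)-15-(tert-butyldiphenylsilyloxy)-1-hydroxy-8-(3-methylbutanoyloxy)-3,10-epoxygermacra-2,4,11(13)-trien-12,6-olide | C=C1C(=O)O[C@H]2/C=C(/CO[Si](c4ccccc4)(c4ccccc4)C(C)(C)C)C3=CC(O)[C@@](C)(C[C@@H](OC(=O)CC(C)C)[C@@H]12)O3
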